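## Retrosynthetic overview

1. Target 12 ⇐ anti hydrolysis at the allylic C5 of the syn-5,6-epoxide 11, which already carries both benzoates and masks the trans-5,6-diol.
2. 11 ⇐ a C2 carbinol trans to C1–OH, made by oxidising the cis C2–OH of 8 to enone 9 and reducing it under direction of the C1 hydroxyl (net inversion at C2).
3. 8 ⇐ hydroxyl-directed epoxidation of dienol 6, in which the tertiary C1–OH delivers oxygen to C5=C6 on its own face.
4. 6 ⇐ (1S,2R)-diol acid 2 (CO2H → CH2OBz, C2–OH silylated) ⇐ benzoic acid 1 by enzymatic arene cis-dihydroxylation, which sets C1 and the provisional C2 centre.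
5. Rings: the carbocycle is the benzene ring of 1, dearomatised and never re-formed; the only ring built is the oxirane (step 6), opened again in step 11.

Assumption: ring atoms are numbered as in the target (C1 bears CH2OBz, C2 bears OBz, C3=C4, C5, C6); the dioxygenase strain Cupriavidus necator B9 is obtained from a culture collection and gives the known (1S,2R)-diol acid in >95% ee.

## Route

Step 1
Reactants: 1 benzoic acid
Product: 2 (1S,2R)-1,2-dihydroxycyclohexa-3,5-diene-1-carboxylic acid
Conditions: whole cells of Cupriavidus necator B9 (benzoate 1,2-dioxygenase; no diol dehydrogenase), air, fructose, phosphate-buffered mineral medium pH 7, 30 °C; then pH 3, EtOAc extraction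
Reagents that add atoms: dioxygen, O=O
Why: Benzoate 1,2-dioxygenase, a Rieske-type arene dioxygenase, adds both atoms of O2 to the ipso and ortho carbons from one face of the achiral arene (enzymatic asymmetric cis-dihydroxylation), setting C1 (S) and C2 (R) with both oxygens cis, and the diol accumulates because the mutant cannot dehydrogenate it.

Step 2
Reactants: 2 (1S,2R)-1,2-dihydroxycyclohexa-3,5-diene-1-carboxylic acid
Product: 3 methyl (1S,2R)-1,2-dihydroxycyclohexa-3,5-diene-1-carboxylate
Conditions: MeI, K2CO3, DMF, 0 °C → rt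
Reagents that add atoms: iodomethane, CI
Why: Carboxylate O-alkylation (SN2 on MeI) under mild base esterifies the acid without exposing the acid-sensitive dienediol to acid, and no stereocentre is touched.

Step 3
Reactants: 3 methyl (1S,2R)-1,2-dihydroxycyclohexa-3,5-diene-1-carboxylate
Product: 4 methyl (1S,2R)-2-[(tert-butyldimethylsilyl)oxy]-1-hydroxycyclohexa-3,5-diene-1-carboxylate
Conditions: TBSCl, imidazole, DMF, 0 °C → rt
Reagents that add atoms: tert-butyldimethylsilyl chloride, CC(C)(C)[Si](C)(C)Cl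
Why: Silyl ether formation is selective for the secondary C2–OH over the tertiary, ester-flanked C1–OH, and it masks the only other hydroxyl that could direct the later epoxidation.

Step 4
Reactants: 4 methyl (1S,2R)-2-[(tert-butyldimethylsilyl)oxy]-1-hydroxycyclohexa-3,5-diene-1-carboxylate
Product: 5 (1R,6R)-6-[(tert-butyldimethylsilyl)oxy]-1-(hydroxymethyl)cyclohexa-2,4-dien-1-ol
Conditions: LiAlH4, THF, −20 °C → 0 °C; H2O work-up
Reagents that add atoms: none
Why: Hydride reduction of the ester gives the primary alcohol while the silyl ether and the diene are inert, and the stereocentres are untouched (the descriptor at C1 changes only through substituent priorities).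

Step 5
Reactants: 5 (1R,6R)-6-[(tert-butyldimethylsilyl)oxy]-1-(hydroxymethyl)cyclohexa-2,4-dien-1-ol
Product: 6 [(1R,6R)-6-[(tert-butyldimethylsilyl)oxy]-1-hydroxycyclohexa-2,4-dien-1-yl]methyl benzoate
Conditions: BzCl (1.1 equiv), pyridine, CH2Cl2, −20 °C → 0 °C
Reagents that add atoms: benzoyl chloride, O=C(Cl)c1ccccc1
Why: Nucleophilic acyl substitution is far faster at the primary alcohol than at the tertiary C1–OH, so the CH2OBz group of the target is installed selectively.

Step 6
Reactants: 6 [(1R,6R)-6-[(tert-butyldimethylsilyl)oxy]-1-hydroxycyclohexa-2,4-dien-1-yl]methyl benzoate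
Product: 7 [(1S,2S,3R,6S)-3-[(tert-butyldimethylsilyl)oxy]-2-hydroxy-7-oxabicyclo[4.1.0]hept-4-en-2-yl]methyl benzoate (oxirane syn to the tertiary OH)
Conditions: VO(acac)2 (5 mol%), t-BuOOH (anhydrous, 1.5 equiv), CH2Cl2, 0 °C → rt
Reagents that add atoms: tert-butyl hydroperoxide, CC(C)(C)OO
Why: In this hydroxyl-directed vanadium-catalysed epoxidation the tertiary allylic C1 alkoxide binds the metal and delivers the peroxide oxygen only to the adjacent C5=C6 bond on the face of C1–OH, setting C5 and C6, while C3=C4 has no free allylic hydroxyl and its lower face is screened by the silyl ether.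

Step 7
Reactants: 7 [(1S,2S,3R,6S)-3-[(tert-butyldimethylsilyl)oxy]-2-hydroxy-7-oxabicyclo[4.1.0]hept-4-en-2-yl]methyl benzoate
Product: 8 [(1S,2R,3R,6S)-2,3-dihydroxy-7-oxabicyclo[4.1.0]hept-4-en-2-yl]methyl benzoate (2,3-cis-diol)
Conditions: TBAF, AcOH (1:1), THF, 0 °C
Reagents that add atoms: none
Why: Fluoride-induced desilylation frees the C2–OH, acetic acid buffering suppresses benzoyl migration, and the syn-epoxy alcohol cannot undergo Payne rearrangement.

Step 8
Reactants: 8 [(1S,2R,3R,6S)-2,3-dihydroxy-7-oxabicyclo[4.1.0]hept-4-en-2-yl]methyl benzoate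
Product: 9 [(1S,2S,6S)-2-hydroxy-3-oxo-7-oxabicyclo[4.1.0]hept-4-en-2-yl]methyl benzoate
Conditions: Dess–Martin periodinane, pyridine, CH2Cl2, 0 °C → rt
Reagents that add atoms: none
Why: Dess–Martin oxidation converts the only secondary alcohol into the enone, erasing the wrongly configured C2 centre, while the tertiary OH, the epoxide and the benzoate are inert under pyridine buffering.

Step 9
Reactants: 9 [(1S,2S,6S)-2-hydroxy-3-oxo-7-oxabicyclo[4.1.0]hept-4-en-2-yl]methyl benzoate
Product: 10 [(1S,2R,3S,6S)-2,3-dihydroxy-7-oxabicyclo[4.1.0]hept-4-en-2-yl]methyl benzoate (2,3-trans-diol)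
Conditions: Me4NBH(OAc)3, MeCN/AcOH (10:1), −40 °C → −20 °C; cold NaHCO3 quench
Reagents that add atoms: none
Why: In this hydroxyl-directed (Evans–Saksena) 1,2-reduction the C1–OH exchanges onto boron and hands the hydride to the carbonyl face it occupies, so the new C2–OH is trans to C1–OH and cis to CH2OBz, a net inversion of the enzymatically set C2 centre.

Step 10
Reactants: 10 [(1S,2R,3S,6S)-2,3-dihydroxy-7-oxabicyclo[4.1.0]hept-4-en-2-yl]methyl benzoate
Product: 11 [(1S,2R,3S,6S)-3-(benzoyloxy)-2-hydroxy-7-oxabicyclo[4.1.0]hept-4-en-2-yl]methyl benzoate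
Conditions: Bz2O, Et3N, DMAP (cat.), CH2Cl2, 0 °C → rt
Reagents that add atoms: benzoic anhydride, O=C(OC(=O)c1ccccc1)c1ccccc1
Why: DMAP-catalysed acylation benzoylates the single secondary hydroxyl while the tertiary C1–OH does not react, and the chloride-free anhydride conditions spare the vinyl oxirane.

Step 11
Reactants: 11 [(1S,2R,3S,6S)-3-(benzoyloxy)-2-hydroxy-7-oxabicyclo[4.1.0]hept-4-en-2-yl]methyl benzoate
Product: 12 [(1S,2S,5R,6S)-2-(benzoyloxy)-1,5,6-trihydroxycyclohex-3-en-1-yl]methyl benzoate (CNP0141358.1)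
Conditions: HClO4 (cat., 0.05 M), THF/H2O (2:1), 0 °C → rt
Reagents that add atoms: water, O
Why: In the acid-catalysed hydrolysis of the vinyl epoxide water attacks the allylic C5 rather than the neopentyl C6, with inversion (trans-diaxial opening), so C6–OH stays cis to C1–OH and the new C5–OH is cis to the C2 benzoate, which is the target.

## Compound list

1 | benzoic acid | O=C(O)c1ccccc1 | starting material
2 | (1S,2R)-1,2-dihydroxycyclohexa-3,5-diene-1-carboxylic acid | OC(=O)[C@@]1(O)[C@H](O)C=CC=C1 | intermediate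
3 | methyl (1S,2R)-1,2-dihydroxycyclohexa-3,5-diene-1-carboxylate | COC(=O)[C@@]1(O)[C@H](O)C=CC=C1 | intermediate
4 | methyl (1S,2R)-2-[(tert-butyldimethylsilyl)oxy]-1-hydroxycyclohexa-3,5-diene-1-carboxylate | COC(=O)[C@@]1(O)[C@H](O[Si](C)(C)C(C)(C)C)C=CC=C1 | intermediate
5 | (1R,6R)-6-[(tert-butyldimethylsilyl)oxy]-1-(hydroxymethyl)cyclohexa-2,4-dien-1-ol | OC[C@@]1(O)[C@H](O[Si](C)(C)C(C)(C)C)C=CC=C1 | intermediate
6 | [(1R,6R)-6-[(tert-butyldimethylsilyl)oxy]-1-hydroxycyclohexa-2,4-dien-1-yl]methyl benzoate | O=C(OC[C@@]1(O)[C@H](O[Si](C)(C)C(C)(C)C)C=CC=C1)c1ccccc1 | intermediate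
7 | [(1S,2S,3R,6S)-3-[(tert-butyldimethylsilyl)oxy]-2-hydroxy-7-oxabicyclo[4.1.0]hept-4-en-2-yl]methyl benzoate | O=C(OC[C@@]1(O)[C@H](O[Si](C)(C)C(C)(C)C)C=C[C@@H]2O[C@H]12)c1ccccc1 | intermediate
8 | [(1S,2R,3R,6S)-2,3-dihydroxy-7-oxabicyclo[4.1.0]hept-4-en-2-yl]methyl benzoate | O=C(OC[C@@]1(O)[C@H](O)C=C[C@@H]2O[C@H]12)c1ccccc1 | intermediate
9 | [(1S,2S,6S)-2-hydroxy-3-oxo-7-oxabicyclo[4.1.0]hept-4-en-2-yl]methyl benzoate | O=C(OC[C@@]1(O)C(=O)C=C[C@@H]2O[C@H]12)c1ccccc1 | intermediate
10 | [(1S,2R,3S,6S)-2,3-dihydroxy-7-oxabicyclo[4.1.0]hept-4-en-2-yl]methyl benzoate | O=C(OC[C@@]1(O)[C@@H](O)C=C[C@@H]2O[C@H]12)c1ccccc1 | intermediate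
11 | [(1S,2R,3S,6S)-3-(benzoyloxy)-2-hydroxy-7-oxabicyclo[4.1.0]hept-4-en-2-yl]methyl benzoate | O=C(OC[C@@]1(O)[C@@H](OC(=O)c2ccccc2)C=C[C@@H]3O[C@H]13)c1ccccc1 | intermediate
12 | [(1S,2S,5R,6S)-2-(benzoyloxy)-1,5,6-trihydroxycyclohex-3-en-1-yl]methyl benzoate | O=C(OC[C@@]1(O)[C@@H](OC(=O)c2ccccc2)C=C[C@@H](O)[C@@H]1O)c1ccccc1 | target

## Step count and risks

Total steps: 11. Longest linear sequence: 11 steps (fully linear from benzoic acid).

The three steps most likely to fail:

Step 6 (directed epoxidation of a conjugated diene). The risks are attack at C3=C4 and loss of the vinyl oxirane on the Lewis-acidic metal. The fallback sets out from 6 and builds the epoxide by ring closure instead of oxygen transfer. OsO4 with TMEDA (CH2Cl2, −78 °C; NaHSO3 work-up) dihydroxylates C5=C6 on the face of the hydrogen-bonding C1–OH to give the all-cis triol [(1S,2R,5S,6S)-2-[(tert-butyldimethylsilyl)oxy]-1,5,6-trihydroxycyclohex-3-en-1-yl]methyl benzoate F1. MnO2 (CH2Cl2, rt) oxidises only the allylic C5 carbinol to the enone [(1S,2R,6R)-2-[(tert-butyldimethylsilyl)oxy]-1,6-dihydroxy-5-oxocyclohex-3-en-1-yl]methyl benzoate F2. Me4NBH(OAc)3 (MeCN/AcOH, −30 °C), bound to the C6 and C1 hydroxyls, delivers hydride to their face and gives the 5,6-trans triol [(1S,2R,5R,6S)-2-[(tert-butyldimethylsilyl)oxy]-1,5,6-trihydroxycyclohex-3-en-1-yl]methyl benzoate F3. Mitsunobu cyclodehydration (PPh3, DIAD, THF, 0 °C) then activates the less hindered allylic C5–OH, which the C6 oxygen displaces with inversion, and the route is rejoined at 7.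

Step 9 (directed reduction). The risks are that the cis-diol forms instead, which is 8 again, or that the oxirane suffers in acetic acid. The fallback sets out from 8 and inverts C2 by substitution instead of by redox. Benzoic acid, PPh3 and DIAD in toluene (0 °C → rt) displace the activated allylic C2–OH by benzoate with inversion and give the trans benzoate directly. This detour forms no new compound (F0), skips 9 and 10, and rejoins the route at 11.

Step 11 (epoxide hydrolysis). The risks are 1,4-addition at C3 or participation of the C2 benzoate under cationic conditions. The fallback sets out from 11 and opens the oxirane under neutral metal catalysis. [Rh(CO)2Cl]2 (cat.) with 4-methoxybenzyl alcohol in THF at rt adds the alcohol anti at the allylic C5 to give the ether [(1S,2S,5R,6S)-2-(benzoyloxy)-1,6-dihydroxy-5-[(4-methoxybenzyl)oxy]cyclohex-3-en-1-yl]methyl benzoate F4. DDQ (CH2Cl2/pH 7 buffer, 0 °C) then cleaves the ether, and the route is rejoined at 12.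

## Further compounds

F1 | step 6 | [(1S,2R,5S,6S)-2-[(tert-butyldimethylsilyl)oxy]-1,5,6-trihydroxycyclohex-3-en-1-yl]methyl benzoate | O=C(OC[C@@]1(O)[C@H](O[Si](C)(C)C(C)(C)C)C=C[C@H](O)[C@@H]1O)c1ccccc1
F2 | step 6 | [(1S,2R,6R)-2-[(tert-butyldimethylsilyl)oxy]-1,6-dihydroxy-5-oxocyclohex-3-en-1-yl]methyl benzoate | O=C(OC[C@@]1(O)[C@H](O[Si](C)(C)C(C)(C)C)C=CC(=O)[C@@H]1O)c1ccccc1
F3 | step 6 | [(1S,2R,5R,6S)-2-[(tert-butyldimethylsilyl)oxy]-1,5,6-trihydroxycyclohex-3-en-1-yl]methyl benzoate | O=C(OC[C@@]1(O)[C@H](O[Si](C)(C)C(C)(C)C)C=C[C@@H](O)[C@@H]1O)c1ccccc1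
F0 | step 9 | none | none
F4 | step 11 | [(1S,2S,5R,6S)-2-(benzoyloxy)-1,6-dihydroxy-5-[(4-methoxybenzyl)oxy]cyclohex-3-en-1-yl]methyl benzoate | O=C(OC[C@@]1(O)[C@@H](OC(=O)c2ccccc2)C=C[C@@H](OCc2ccc(OC)cc2)[C@@H]1O)c1ccccc1
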